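**Assumption:** the (R)-t-BuPyOx antipode is assigned to give 2S by analogy with the facial model for cyclic enones (from memory, not verified for this substrate); confirm by CD/rotation on 11 and swap to the (S)-ligand if the sense is opposite.

## Retrosynthetic overview
1. Target ⇐ global removal of three MOM ethers from the tris-MOM (2S)-flavanone.
2. C2–C1′ bond and the only stereocentre ⇐ Pd(II)/PyOx-catalysed asymmetric conjugate addition of a 4-MOMO-3-prenylphenylboronic acid to a 5,7-bis(MOMO)-8-prenylchromone.
3. Chromone ⇐ DMF-DMA annulation of 2-hydroxy-3-prenyl-4,6-bis(MOMO)acetophenone ⇐ C-prenylation and selective bis-MOM protection of phloroacetophenone.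
4. Boronic acid ⇐ 4-bromophenol by ortho-C-prenylation, MOM protection and Br/Li/B exchange.
5. Ring order: A ring purchased → pyranone C ring closed (achiral chromone) → B ring attached with creation of C2.

## Route

**Step 1**
Reactants: 1 (2,4,6-trihydroxyacetophenone), 2 (prenyl bromide)
Product: 3, 1-[2,4,6-trihydroxy-3-(3-methylbut-2-en-1-yl)phenyl]ethan-1-one
Conditions: DBU (1.1 equiv), 2 (1.0 equiv), THF, 0 °C → rt
Reagents that add atoms: prenyl bromide, CC(C)=CCBr
Why: Direct C-alkylation of the phloroglucinol anion; the two ring CH positions are equivalent, so only one mono-C-prenyl product is possible (moderate yield, di-C- and O-prenyl by-products removed by chromatography).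

**Step 2**
Reactants: 3
Product: 4, 1-[2-hydroxy-4,6-bis(methoxymethoxy)-3-(3-methylbut-2-en-1-yl)phenyl]ethan-1-one
Conditions: MOMCl (2.2 equiv), i-Pr2NEt, CH2Cl2, 0 °C → rt
Reagents that add atoms: chloromethyl methyl ether, COCCl
Why: Selective O-alkylation: the 4-OH and the less hindered ortho OH (flanked by H) react, while the 2-OH, buttressed by the prenyl group and chelated to the acetyl, stays free; this is the OH that later becomes O1 next to the prenyl (C8).

**Step 3**
Reactants: 4
Product: 5, 5,7-bis(methoxymethoxy)-8-(3-methylbut-2-en-1-yl)-4H-chromen-4-one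
Conditions: DMF-DMA (3 equiv), PhMe, 95 °C; concentrate; then 1 M aq HCl/CH2Cl2, rt, ≤1 h, NaHCO3 quench
Reagents that add atoms: N,N-dimethylformamide dimethyl acetal, CN(C)C(OC)OC (supplies C2)
Why: Enaminone formation at the acetyl CH3, then acid-promoted oxa-Michael addition/elimination of Me2NH (enaminone chromone synthesis); brief dilute acid closes the ring faster than it cleaves aryl MOM ethers.

**Step 4**
Reactants: 6 (4-bromophenol), 2 (prenyl bromide)
Product: 7, 4-bromo-2-(3-methylbut-2-en-1-yl)phenol
Conditions: NaH (1.0 equiv), PhMe, 0 °C; then 2, rt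
Reagents that add atoms: prenyl bromide, CC(C)=CCBr
Why: Ortho-selective C-alkylation of the tight sodium phenoxide ion pair in a non-polar solvent; the para position is blocked by Br.

**Step 5**
Reactants: 7
Product: 8, 4-bromo-1-(methoxymethoxy)-2-(3-methylbut-2-en-1-yl)benzene
Conditions: MOMCl, i-Pr2NEt, CH2Cl2, 0 °C → rt
Reagents that add atoms: chloromethyl methyl ether, COCCl
Why: Standard phenol O-alkylation (Williamson type) to mask the acidic OH before metalation.

**Step 6**
Reactants: 8
Product: 9, [4-(methoxymethoxy)-3-(3-methylbut-2-en-1-yl)phenyl]boronic acid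
Conditions: n-BuLi, THF, −78 °C; B(Oi-Pr)3, −78 °C → rt; aq NH4Cl
Reagents that add atoms: triisopropyl borate, CC(C)OB(OC(C)C)OC(C)C; water, O
Why: Br/Li exchange at −78 °C is much faster than ortho-lithiation or benzylic/allylic deprotonation; borate trapping and mild hydrolysis give the boronic acid with the MOM ether intact.

**Step 7**
Reactants: 5, 9 (2 equiv)
Product: 10, (2S)-5,7-bis(methoxymethoxy)-2-[4-(methoxymethoxy)-3-(3-methylbut-2-en-1-yl)phenyl]-8-(3-methylbut-2-en-1-yl)-2,3-dihydro-4H-chromen-4-one
Conditions: Pd(OCOCF3)2 (5 mol %), (R)-t-BuPyOx (6 mol %), NH4PF6 (30 mol %), H2O (5 equiv), ClCH2CH2Cl, 60 °C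
Reagents that add atoms: none beyond reactant 9 (aryl group); the C3 proton comes from water
Why: Pd(II)-catalysed asymmetric conjugate addition of an arylboronic acid to the chromone enone (transmetalation, migratory insertion, protonolysis of the Pd enolate); the ligand's tert-butyl group directs the aryl to the Re face of C2, giving 2S under non-basic conditions that do not open the flavanone.

**Step 8**
Reactants: 10
Product: 11, Euchrestaflavanone A, (2S)-5,7-dihydroxy-2-[4-hydroxy-3-(3-methylbut-2-en-1-yl)phenyl]-8-(3-methylbut-2-en-1-yl)-2,3-dihydro-4H-chromen-4-one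
Conditions: 3 M aq HCl/MeOH (1:4), 45–50 °C, TLC control (about 1 h); NaHCO3 workup
Reagents that add atoms: none
Why: Acid-catalysed acetal (MOM) cleavage; no base is used, so C2 is not epimerised by retro-oxa-Michael opening, and short mild treatment limits cyclisation of the prenyl groups onto the adjacent phenols.

## Compound list
1 | 2,4,6-trihydroxyacetophenone | CC(=O)c1c(O)cc(O)cc1O | starting material
2 | prenyl bromide (1-bromo-3-methylbut-2-ene) | CC(C)=CCBr | starting material
3 | 1-[2,4,6-trihydroxy-3-prenylphenyl]ethanone | CC(=O)c1c(O)cc(O)c(CC=C(C)C)c1O | intermediate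
4 | 1-[2-hydroxy-4,6-bis(methoxymethoxy)-3-prenylphenyl]ethanone | CC(=O)c1c(O)c(CC=C(C)C)c(OCOC)cc1OCOC | intermediate
5 | 5,7-bis(methoxymethoxy)-8-prenyl-4H-chromen-4-one | O=c1ccoc2c(CC=C(C)C)c(OCOC)cc(OCOC)c12 | intermediate
6 | 4-bromophenol | Oc1ccc(Br)cc1 | starting material
7 | 4-bromo-2-prenylphenol | CC(C)=CCc1cc(Br)ccc1O | intermediate
8 | 4-bromo-1-(methoxymethoxy)-2-prenylbenzene | CC(C)=CCc1cc(Br)ccc1OCOC | intermediate
9 | [4-(methoxymethoxy)-3-prenylphenyl]boronic acid | CC(C)=CCc1cc(B(O)O)ccc1OCOC | intermediate
10 | (2S)-5,7-bis(methoxymethoxy)-2-[4-(methoxymethoxy)-3-prenylphenyl]-8-prenylchroman-4-one | CC(C)=CCc1cc([C@@H]2CC(=O)c3c(OCOC)cc(OCOC)c(CC=C(C)C)c3O2)ccc1OCOC | intermediate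
11 | Euchrestaflavanone A, (2S)-5,7,4′-trihydroxy-8,3′-diprenylflavanone | CC(C)=CCc1cc([C@@H]2CC(=O)c3c(O)cc(O)c(CC=C(C)C)c3O2)ccc1O | target

## Summary
Total steps: 8 (convergent).
Longest linear sequence: 5 steps (1 → 3 → 4 → 5 → 10 → 11; the aryl branch 6 → 7 → 8 → 9 → 10 → 11 is also 5).

Three steps most likely to fail, each with a fallback:

1. **Step 7 (asymmetric conjugate addition).** The chromone is electron-rich and peri-substituted, two prenyl olefins are exposed to cationic Pd(II), and the ee and sense of induction are unproven on this substrate. Fallback: Claisen–Schmidt condensation of 4 with 4-(methoxymethoxy)-3-prenylbenzaldehyde (from 8 by Li/DMF formylation) to the 2′-hydroxychalcone, oxa-Michael cyclisation (NaOAc/EtOH, or a cinchona-thiourea catalyst), then preparative chiral SFC of 10 to isolate the 2S enantiomer.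

2. **Step 2 (regioselective bis-MOM protection).** Protecting the wrong ortho OH would lead to the 6-prenyl series. Fallback: start from 2-hydroxy-4,6-bis(methoxymethoxy)acetophenone (from 1, no regiochemical issue), iodinate ortho to the free OH at C3, and install the prenyl group by Stille coupling with tributyl(prenyl)stannane to reach 4 unambiguously.

3. **Step 8 (acidic MOM removal).** Acid can cyclise a prenyl group onto a neighbouring phenol (2,2-dimethylchroman formation) or erode ee. Fallback: change the protecting-group strategy to TBS ethers (TBSCl in place of MOMCl in steps 2 and 5) and unveil with buffered fluoride (HF·pyridine or TBAF/AcOH), avoiding protic acid and free phenoxide.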